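Ring B carries the aroyl group (C1) next to the formyl group (C2), with oxygen at C3 and C5 and prenyl at C6. Replacing the C1 aroyl by OH therefore reveals 3-prenylphloroglucinaldehyde. The congested diaryl ketone bond (ring B C1–CO) is thus disconnected as an ipso exchange of a phenolic C–O bond for a C–acyl bond. The formyl group serves as tether. Its N-aroylhydrazone with the dibrominated ring A hydrazide is oxidised with lead(IV) acetate (Kotali reaction), which expels N2, delivers the aroyl carbon intramolecularly onto C1 and returns the free aldehyde in one operation. The precursor is a simple condensation product of two arenes, and one BCl3 treatment finishes.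

Key step: step 7

Remark on the chemistry: the SMILES holds no stereocentre, and the prenyl double bond bears two identical methyl groups. Rotation about both aryl–carbonyl bonds is assumed fast at room temperature, so the target is treated as achiral and no stereocontrol is needed.

Step 1
Reactants: 1 3,5-dimethoxytoluene
Product: 3 2,6-dimethoxy-4-methylbenzoic acid, via aryllithium 2 (not isolated)
Conditions: n-BuLi (1.1 equiv), THF, 0 °C → rt; CO2 (s), −78 °C → rt; aq HCl
Reagents that add atoms: carbon dioxide O=C=O; n-butyllithium [Li]CCCC (lithium of 2 only)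
Why: Directed ortho-metalation, in which the C–H flanked by both methoxy groups is the most acidic and doubly coordinated site, so lithiation followed by carboxylation should give only the 2,6-dimethoxy acid.

Step 2
Reactants: 3 2,6-dimethoxy-4-methylbenzoic acid
Product: 4 3,5-dibromo-2,6-dimethoxy-4-methylbenzoic acid
Conditions: Br2 (2.2 equiv), AcOH, rt, dark
Reagents that add atoms: bromine BrBr
Why: Electrophilic aromatic bromination, in which the only two free ring positions are equivalent and each is activated by both methoxy groups and the methyl group, while ionic conditions in the dark should spare the benzylic methyl.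

Step 3
Reactants: 4 3,5-dibromo-2,6-dimethoxy-4-methylbenzoic acid
Product: 6 3,5-dibromo-2,6-dimethoxy-4-methylbenzohydrazide, via acid chloride 5 (not isolated)
Conditions: (COCl)2, cat. DMF, CH2Cl2, 0 °C → rt; evaporate; N2H4·H2O (10 equiv), THF, 0 °C
Reagents that add atoms: hydrazine NN; oxalyl chloride O=C(Cl)C(=O)Cl (chlorine of 5 only)
Why: Acyl chloride formation and N-acylation, in which the small alpha-effect nucleophile hydrazine should reach even this di-ortho-substituted acyl chloride, and its large excess together with the crowding suppresses double acylation.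

Step 4
Reactants: 7 2,4,6-trihydroxybenzaldehyde; 8 prenyl bromide (1-bromo-3-methylbut-2-ene)
Product: 9 2,4,6-trihydroxy-3-(3-methylbut-2-en-1-yl)benzaldehyde
Conditions: KOH (1 equiv), H2O, 0 °C → rt, 8 as limiting reagent
Reagents that add atoms: none
Why: C-alkylation of the ambident phloroglucinolate anion in water, where hydrogen bonding shields oxygen; the two free ring carbons of 7 are equivalent, so mono-C-prenylation can give only one constitution, and keeping 8 limiting curbs double alkylation.

Step 5
Reactants: 9 2,4,6-trihydroxy-3-(3-methylbut-2-en-1-yl)benzaldehyde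
Product: 10 2-hydroxy-4,6-bis(methoxymethoxy)-3-(3-methylbut-2-en-1-yl)benzaldehyde
Conditions: MOMCl (2.1 equiv), iPr2NEt, CH2Cl2, 0 °C
Reagents that add atoms: chloromethyl methyl ether COCCl
Why: Selective MOM ether formation, in which the non-chelated 4-OH reacts first and the less hindered 6-OH second, after which the 2-OH, wedged between prenyl and formyl and locked in the hydrogen bond to C=O, should stay free.

Step 6
Reactants: 6 3,5-dibromo-2,6-dimethoxy-4-methylbenzohydrazide; 10 2-hydroxy-4,6-bis(methoxymethoxy)-3-(3-methylbut-2-en-1-yl)benzaldehyde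
Product: 11 (E)-3,5-dibromo-N'-[2-hydroxy-4,6-bis(methoxymethoxy)-3-(3-methylbut-2-en-1-yl)benzylidene]-2,6-dimethoxy-4-methylbenzohydrazide
Conditions: EtOH, cat. AcOH, reflux
Reagents that add atoms: none
Why: Acid-catalysed condensation of an aldehyde and an acylhydrazide to the N-acylhydrazone, helped by the O–H···N hydrogen bond that also fixes the E geometry, with the reacting NH2 lying far from the crowded aroyl group.

Step 7
Reactants: 11 (E)-3,5-dibromo-N'-[2-hydroxy-4,6-bis(methoxymethoxy)-3-(3-methylbut-2-en-1-yl)benzylidene]-2,6-dimethoxy-4-methylbenzohydrazide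
Product: 15 2-(3,5-dibromo-2,6-dimethoxy-4-methylbenzoyl)-4,6-bis(methoxymethoxy)-3-(3-methylbut-2-en-1-yl)benzaldehyde, via azoacetate 12 (not isolated), via bridged oxadiazoline 13 (not isolated), via aryloxycarbene 14 (not isolated)
Conditions: Pb(OAc)4 (1.1 equiv), THF, 0 °C → rt, light excluded
Reagents that add atoms: lead(IV) acetate CC(=O)O[Pb](OC(C)=O)(OC(C)=O)OC(C)=O (acetoxy group of 12 only)
Why: Kotali reaction, the known lead(IV) oxidation of salicylaldehyde and o-hydroxyaryl ketone N-acylhydrazones to 1,2-diacylbenzenes, in which Pb(IV) attacks the hydrazone N–H and transfers acetate to the benzylic carbon to give azoacetate 12. Assisted by the free ortho OH, 12 loses acetate, the acyl oxygen closes the five-membered Δ3-1,3,4-oxadiazoline ring on the benzylic carbon (5-exo) and the phenol oxygen closes the six-membered 1,3-dioxine ring on the resulting C2 cation (6-endo), giving 13; both rings are transient and none remains in 15. Cycloreversion of N2 leaves a carbonyl ylide that splits into the free formyl group and aryloxycarbene 14, and ipso attack of this nucleophilic carbene carbon on ring B C1 (spiro-oxirane, Smiles-type 1,2 O→C aryl shift) forms the ketone, the former phenol oxygen becoming the ketone oxygen. The closest mechanistic relatives are the thermal decay of 2-alkoxy-Δ3-1,3,4-oxadiazolines to oxycarbenes and the Smiles rearrangement, and no stereocentre is created. Site selectivity (the C1–O beside the prenyl group, not C3–O or C5–O) is secured because only that hydroxyl is free, and chemoselectivity over the prenyl alkene, the MOM acetals and the aryl bromides rests on the much faster reaction of Pb(IV) with the hydrazone N–H at or below room temperature. The ipso step is favoured by the just released ortho formyl group, which takes up the negative charge, by the two MOM-oxy groups standing meta to C1 (inductive pull, no resonance push), and by its three-atom intramolecular reach, which should make it insensitive to the four ortho substituents that hamper bimolecular unions.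

Step 8
Reactants: 15 2-(3,5-dibromo-2,6-dimethoxy-4-methylbenzoyl)-4,6-bis(methoxymethoxy)-3-(3-methylbut-2-en-1-yl)benzaldehyde
Product: 16 Pestalone D, 2-(3,5-dibromo-2-hydroxy-6-methoxy-4-methylbenzoyl)-4,6-dihydroxy-3-(3-methylbut-2-en-1-yl)benzaldehyde
Conditions: BCl3 (5 equiv), CH2Cl2, −78 → −10 °C; ice-water
Reagents that add atoms: none
Why: Chelation-directed ether cleavage, in which BCl3 bound between the ketone oxygen and one of the two equivalent ortho methoxy groups of ring A removes that methyl by chloride attack, the resulting boron chelate shields the second methoxy group, the same Lewis acid cleaves both MOM acetals, and the low temperature should spare the prenyl group.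

Compound list
1 | 3,5-dimethoxytoluene | COc1cc(C)cc(OC)c1 | starting material
2 | (2,6-dimethoxy-4-methylphenyl)lithium | [Li]c1c(OC)cc(C)cc1OC | intermediate
3 | 2,6-dimethoxy-4-methylbenzoic acid | COc1cc(C)cc(OC)c1C(=O)O | intermediate
4 | 3,5-dibromo-2,6-dimethoxy-4-methylbenzoic acid | COc1c(Br)c(C)c(Br)c(OC)c1C(=O)O | intermediate
5 | 3,5-dibromo-2,6-dimethoxy-4-methylbenzoyl chloride | COc1c(Br)c(C)c(Br)c(OC)c1C(Cl)=O | intermediate
6 | 3,5-dibromo-2,6-dimethoxy-4-methylbenzohydrazide | COc1c(Br)c(C)c(Br)c(OC)c1C(=O)NN | intermediate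
7 | 2,4,6-trihydroxybenzaldehyde | O=Cc1c(O)cc(O)cc1O | starting material
8 | prenyl bromide (1-bromo-3-methylbut-2-ene) | CC(C)=CCBr | starting material
9 | 2,4,6-trihydroxy-3-(3-methylbut-2-en-1-yl)benzaldehyde | O=Cc1c(O)cc(O)c(CC=C(C)C)c1O | intermediate
10 | 2-hydroxy-4,6-bis(methoxymethoxy)-3-(3-methylbut-2-en-1-yl)benzaldehyde | COCOc1cc(OCOC)c(CC=C(C)C)c(O)c1C=O | intermediate
11 | (E)-N-aroylhydrazone of 10 with 6 | COCOc1cc(OCOC)c(CC=C(C)C)c(O)c1/C=N/NC(=O)c1c(OC)c(Br)c(C)c(Br)c1OC | intermediate
12 | azoacetate, aryl-CH(OAc)-N=N-C(=O)-aryl' (racemic, transient) | COCOc1cc(OCOC)c(CC=C(C)C)c(O)c1C(OC(C)=O)N=NC(=O)c1c(OC)c(Br)c(C)c(Br)c1OC | intermediate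
13 | 2,4-azo-bridged 2-aryl-4H-1,3-benzodioxine (bicyclic Δ3-1,3,4-oxadiazoline; racemic, bridgeheads fixed relative to each other by the bridge) | COCOc1cc(OCOC)c(CC=C(C)C)c2OC3(N=NC(O3)c12)c4c(OC)c(Br)c(C)c(Br)c4OC | intermediate
14 | (2-formylaryloxy)(aryl')carbene | COCOc1cc(OCOC)c(CC=C(C)C)c(O[C]c2c(OC)c(Br)c(C)c(Br)c2OC)c1C=O | intermediate
15 | 2-(3,5-dibromo-2,6-dimethoxy-4-methylbenzoyl)-4,6-bis(methoxymethoxy)-3-(3-methylbut-2-en-1-yl)benzaldehyde | COCOc1cc(OCOC)c(CC=C(C)C)c(C(=O)c2c(OC)c(Br)c(C)c(Br)c2OC)c1C=O | intermediate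
16 | Pestalone D | COc1c(Br)c(C)c(Br)c(O)c1C(=O)c1c(C=O)c(O)cc(O)c1CC=C(C)C | target

Total step count: 8
Longest linear sequence: 6 steps (1, 2, 3, 6, 7, 8)

Steps most likely to fail

1. Step 7.
- Risk: the azoacetate may lose its benzylic hydrogen and aromatise by oxidative cyclisation instead of engaging the phenol. Ring closure at the crowded acyl carbon may be slow, so that Pb(IV) begins a Wessely-type oxidation of the electron-rich phenol ring. The transient carbene may also add to the neighbouring prenyl double bond.
- Fallback: it sets out from 10 and 1 and comes back at 15. It is a polarity-reversed bimolecular union on a tied-back lactone.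
- Ring B partner: 10 with Tf2O/pyridine should give the aryl triflate F1. NaBH4 then gives the benzylic alcohol F2. Pd(OAc)2/dppp, CO, Et3N in DMF closes the phthalide F3 by carbonylative lactonisation.
- Ring A partner: separately, 1 is brominated (Br2, AcOH) to 2,4,6-tribromo-3,5-dimethoxytoluene F4. The bromine between its two methoxy groups should undergo selective Br/Mg exchange (iPrMgCl·LiCl, THF, −20 °C) to the arylmagnesium chloride F5.
- Union: addition of F5 to F3 gives the keto alcohol F6 (in equilibrium with its lactol), and Dess–Martin oxidation gives 15.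

2. Step 5.
- Risk: poor discrimination between the two hydrogen-bonded ortho hydroxyls, together with over-alkylation in step 4.
- Fallback: it sets out from 7, comes back at 10 and replaces steps 4 and 5. The site of the prenyl group is fixed by a sigmatropic shift instead of by a selective protection.
- Sequence: 7, whose two ortho hydroxyls are still equivalent, with MOMCl (2 equiv)/iPr2NEt gives 2-hydroxy-4,6-bis(methoxymethoxy)benzaldehyde F7. Tsuji–Trost O-allylation with tert-butyl 2-methylbut-3-en-2-yl carbonate and cat. Pd(PPh3)4 gives the 1,1-dimethylallyl ether F8. Heating in toluene triggers the aromatic Claisen rearrangement to the only free ortho carbon, which delivers the normal prenyl group and the free 2-OH of 10.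

3. Step 8.
- Risk: acid-induced ring closure of the prenyl group onto the neighbouring phenol, addition of HCl to the alkene, or loss of the second methyl ether.
- Fallback: it sets out from 4, uses 10 and comes back at 16. Ring A is desymmetrised before the union, so that no Lewis acid meets the prenyl phenol.
- Ring A hydrazide: BCl3 (1.1 equiv, CH2Cl2, 0 °C, carboxyl-directed) gives the hydroxy acid F9. MOMCl/iPr2NEt gives the MOM ether MOM ester F10. LiOH in aqueous THF frees the acid F11. 1-Chloro-N,N,2-trimethylpropenylamine gives, under neutral conditions, the acid chloride F12, and excess hydrazine gives the hydrazide F13.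
- Union and end game: condensation with 10 gives the hydrazone F14. Pb(OAc)4 in THF gives the tris-MOM benzophenone F15. Dilute HCl in aqueous THF/iPrOH at 40 °C gives 16.

Further compounds
F1 | step 7 | 2-formyl-3,5-bis(methoxymethoxy)-6-(3-methylbut-2-en-1-yl)phenyl trifluoromethanesulfonate | COCOc1cc(OCOC)c(CC=C(C)C)c(OS(=O)(=O)C(F)(F)F)c1C=O
F2 | step 7 | 2-(hydroxymethyl)-3,5-bis(methoxymethoxy)-6-(3-methylbut-2-en-1-yl)phenyl trifluoromethanesulfonate | COCOc1cc(OCOC)c(CC=C(C)C)c(OS(=O)(=O)C(F)(F)F)c1CO
F3 | step 7 | 4,6-bis(methoxymethoxy)-7-(3-methylbut-2-en-1-yl)isobenzofuran-1(3H)-one | COCOc1cc(OCOC)c(CC=C(C)C)c2C(=O)OCc12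
F4 | step 7 | 2,4,6-tribromo-3,5-dimethoxytoluene | COc1c(Br)c(C)c(Br)c(OC)c1Br
F5 | step 7 | (3,5-dibromo-2,6-dimethoxy-4-methylphenyl)magnesium chloride | COc1c(Br)c(C)c(Br)c(OC)c1[Mg]Cl
F6 | step 7 | (3,5-dibromo-2,6-dimethoxy-4-methylphenyl)[2-(hydroxymethyl)-3,5-bis(methoxymethoxy)-6-(3-methylbut-2-en-1-yl)phenyl]methanone | COCOc1cc(OCOC)c(CC=C(C)C)c(C(=O)c2c(OC)c(Br)c(C)c(Br)c2OC)c1CO
F7 | step 5 | 2-hydroxy-4,6-bis(methoxymethoxy)benzaldehyde | COCOc1cc(O)c(C=O)c(OCOC)c1
F8 | step 5 | 2,4-bis(methoxymethoxy)-6-[(2-methylbut-3-en-2-yl)oxy]benzaldehyde | COCOc1cc(OC(C)(C)C=C)c(C=O)c(OCOC)c1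
F9 | step 8 | 3,5-dibromo-2-hydroxy-6-methoxy-4-methylbenzoic acid | COc1c(Br)c(C)c(Br)c(O)c1C(=O)O
F10 | step 8 | methoxymethyl 3,5-dibromo-2-methoxy-6-(methoxymethoxy)-4-methylbenzoate | COCOC(=O)c1c(OC)c(Br)c(C)c(Br)c1OCOC
F11 | step 8 | 3,5-dibromo-2-methoxy-6-(methoxymethoxy)-4-methylbenzoic acid | COCOc1c(Br)c(C)c(Br)c(OC)c1C(=O)O
F12 | step 8 | 3,5-dibromo-2-methoxy-6-(methoxymethoxy)-4-methylbenzoyl chloride | COCOc1c(Br)c(C)c(Br)c(OC)c1C(Cl)=O
F13 | step 8 | 3,5-dibromo-2-methoxy-6-(methoxymethoxy)-4-methylbenzohydrazide | COCOc1c(Br)c(C)c(Br)c(OC)c1C(=O)NN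
F14 | step 8 | (E)-N-aroylhydrazone of 10 with F13 | COCOc1cc(OCOC)c(CC=C(C)C)c(O)c1/C=N/NC(=O)c1c(OC)c(Br)c(C)c(Br)c1OCOC
F15 | step 8 | 2-[3,5-dibromo-2-methoxy-6-(methoxymethoxy)-4-methylbenzoyl]-4,6-bis(methoxymethoxy)-3-(3-methylbut-2-en-1-yl)benzaldehyde | COCOc1cc(OCOC)c(CC=C(C)C)c(C(=O)c2c(OC)c(Br)c(C)c(Br)c2OCOC)c1C=O
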